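**Plan**
- Retrosynthesis: (1) cut the methyl ester and the aryl–CO2 bond at C6 (late carboxylation ortho to the 7-OH). (2) Take the C3=C4 alkene back to a chroman-4-one. (3) Cut the C3–C2 bond of the pyran ring (ring C) by a Petasis–Ferrier-type 1,3 O-to-C shift of a 4-methylidene-1,3-benzodioxine, made by methylenation of a salicylate acetonide. (4) Open ring A to a diketo-dioxinone, with the prenyl group from a palladium-catalysed decarboxylative migration and the ring B side chain from a C-acylation.
- Forward order: the chain is built on 2,2,6-trimethyl-1,3-dioxin-4-one, ring A closes by aldol aromatisation with the dioxinone kept, the carbonyl is methylenated, ring C forms by the rearrangement, reduction/dehydration gives the 2H-chromene, then desilylation, carboxylation and esterification.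
- Enabling feature: in ring C, O1–C2(CH3)2 sits on arene carbon C8a and the ortho carbon C4a carries C4. This is exactly the acetonide of a salicylic acid (2,2-dimethyl-1,3-benzodioxin-4-one): the ketal carbon is C2, its phenol oxygen is O1, the carboxyl carbon is C4. Only the lactone oxygen has to be exchanged for the CH2 that becomes C3, and the chromene regiochemistry on ring A is fixed by the aromatisation.
- Helpers: the enol oxygen tether ends as the C4 ketone oxygen and is removed by reduction/dehydration; two TIPS ethers are removed by fluoride.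
- Stereochemistry: the target is achiral; the only stereocenter on the route (C4 of carbinol 18, racemic) is erased by dehydration.

Key step: step 8

Assumption: the β-dicarbonyl compounds 9, 11 and 12 are drawn as keto tautomers although they should be largely enolised; this does not change the chemistry. Locants follow 2H-chromene numbering (O1, C2, C3, C4, C4a, C5–C8, C8a), and the benzodioxine intermediates use the same locants for ring A. Ring A is the hexasubstituted benzene, ring B the 4-hydroxyphenyl ring, ring C the pyran.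

**Route**

Step 1
Reactants: 1 3-(4-hydroxyphenyl)propanoic acid
Product: 3 3-[4-(triisopropylsilyloxy)phenyl]propanoic acid, via silyl ester 2 (not isolated)
Conditions: TIPSCl (2.3 equiv), imidazole, DMF, rt; then K2CO3, THF/H2O, rt; 1 M HCl to pH 3
Reagents that add atoms: triisopropylsilyl chloride, CC(C)[Si](Cl)(C(C)C)C(C)C
Why: Silylation of both acidic OH groups followed by selective hydrolysis of the much more labile silyl ester leaves the aryl TIPS ether (silyl protection of a phenol), which should survive the enolate, palladium, titanium and aluminium chemistry and fall to fluoride at the end.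

Step 2
Reactants: 4 2,2-dimethyl-1,3-dioxane-4,6-dione (Meldrum's acid); 5 3-methylbut-2-en-1-ol (prenol)
Product: 6 3-[(3-methylbut-2-en-1-yl)oxy]-3-oxopropanoic acid (monoprenyl malonate)
Conditions: toluene, 100 °C
Reagents that add atoms: none
Why: Thermal alcoholysis of Meldrum's acid opens the ring at one acyl carbon and releases acetone, which should give the malonic half ester without added acid that could harm the prenyl alkene.

Step 3
Reactants: 6 monoprenyl malonate; 7 2,2,6-trimethyl-4H-1,3-dioxin-4-one
Product: 9 3-methylbut-2-en-1-yl 4-(2,2-dimethyl-4-oxo-4H-1,3-dioxin-6-yl)-3-oxobutanoate, via acyl imidazolide 8 (not isolated)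
Conditions: 6, CDI, THF, rt; separately 7 (2.2 equiv), LiN(SiMe3)2, THF, −78 °C; add 8, −78 to −40 °C; 1 M HCl
Reagents that add atoms: none
Why: Crossed vinylogous Claisen condensation: the lithium dienolate of 7 should be acylated at its γ-carbon (the C6 methyl) by the acyl imidazolide, the excess dienolate covering the acidity of the malonyl partner and of the product.

Step 4
Reactants: 9 keto-ester dioxinone; 3 3-[4-(triisopropylsilyloxy)phenyl]propanoic acid
Product: 11 3-methylbut-2-en-1-yl 2-[(2,2-dimethyl-4-oxo-4H-1,3-dioxin-6-yl)acetyl]-3-oxo-5-[4-(triisopropylsilyloxy)phenyl]pentanoate, via acid chloride 10 (not isolated)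
Conditions: 3, (COCl)2, DMF (cat.), CH2Cl2, 0 °C to rt, evaporate; then 9, MgCl2, pyridine, CH2Cl2, 0 °C, add 10, 0 °C to rt
Reagents that add atoms: none
Why: Soft enolisation with MgCl2/pyridine should give the magnesium chelate of the β-keto ester, which is C-acylated by the acid chloride at the carbon between ketone and ester (magnesium-mediated C-acylation of a β-keto ester).

Step 5
Reactants: 11 diketo-ester dioxinone
Product: 13 7-hydroxy-2,2-dimethyl-8-(3-methylbut-2-en-1-yl)-5-{2-[4-(triisopropylsilyloxy)phenyl]ethyl}-4H-1,3-benzodioxin-4-one, via prenylated diketo-dioxinone 12 (not isolated)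
Conditions: Pd(PPh3)4 (5 mol %), Cs2CO3, THF, 0 °C to rt; cold 1 M HCl
Reagents that add atoms: none
Why: Zerovalent palladium should ionise the prenyl ester (decarboxylative Tsuji–Trost-type allylation), CO2 is lost and the prenyl group is delivered through its CH2 terminus to the methylene between the dioxinone and the ketone (the later C8), after which Cs2CO3 should drive an intramolecular aldol condensation of dioxinone C5 onto the side-chain ketone (6-(enolendo)-exo-trig) and dehydration to ring A with the acetonide intact.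

Step 6
Reactants: 13 benzodioxinone phenol
Product: 14 2,2-dimethyl-8-(3-methylbut-2-en-1-yl)-7-(triisopropylsilyloxy)-5-{2-[4-(triisopropylsilyloxy)phenyl]ethyl}-4H-1,3-benzodioxin-4-one
Conditions: TIPSOTf, 2,6-lutidine, CH2Cl2, 0 °C to rt
Reagents that add atoms: triisopropylsilyl trifluoromethanesulfonate, CC(C)[Si](OS(=O)(=O)C(F)(F)F)(C(C)C)C(C)C
Why: Silyl ether formation with a silyl triflate and a hindered base should cap the acidic 7-OH, which would otherwise protonate the titanium reagent, deactivate the para-disposed carbonyl and later cyclise onto the prenyl group under acid.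

Step 7
Reactants: 14 bis-silylated benzodioxinone
Product: 15 2,2-dimethyl-4-methylidene-8-(3-methylbut-2-en-1-yl)-7-(triisopropylsilyloxy)-5-{2-[4-(triisopropylsilyloxy)phenyl]ethyl}-4H-1,3-benzodioxine
Conditions: Cp2TiMe2 (3 equiv), toluene, 65 °C, dark; filtration through basic alumina
Reagents that add atoms: dimethyltitanocene Cp2TiMe2, C[Ti+2]C.c1cc[cH-]c1.c1cc[cH-]c1
Why: Petasis methylenation: on heating, Cp2TiMe2 loses methane to give Cp2Ti=CH2, which should convert the lactone-type carbonyl C4 into the exocyclic enol ether through an oxatitanacyclobutane, as established for 1,3-dioxan-4-ones and aryl lactones, under non-acidic conditions that keep the ketal, silyl ethers and prenyl group.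

Step 8
Reactants: 15 enol ketal
Product: 17 2,2-dimethyl-8-(3-methylbut-2-en-1-yl)-7-(triisopropylsilyloxy)-5-{2-[4-(triisopropylsilyloxy)phenyl]ethyl}-2,3-dihydro-4H-chromen-4-one, via ion pair 16 (not isolated)
Conditions: Me2AlCl (1.2 equiv), CH2Cl2, −78 °C; 1 M HCl, 0 °C
Reagents that add atoms: none
Why: Proposed new method: Me2AlCl should bind the enol-ether oxygen O3 of 15 and ionise the O3–C2 ketal bond to the contact ion pair 16, an aryloxy-stabilised tertiary oxocarbenium ion held beside the aluminium enolate of the aryl methyl ketone; the enolate CH2 carbon then attacks the carbenium carbon and forms the C3–C2 bond, so that the ring oxygen O3 is exchanged for CH2 (net 1,3 O-to-C shift). The closest known reaction type is the Petasis–Ferrier rearrangement of 4-methylene-1,3-dioxanes to tetrahydropyran-4-ones, established on non-benzo-fused enol acetals but not on a salicylate-derived 4-methylidene-1,3-benzodioxine ketal. Ring C closes in a 6-(enolendo)-endo-trig mode on the O1=C2 oxocarbenium π bond. No stereocenter is formed. The step needs C-attack of the enolate to beat Prins-type capture of the cation by the C8 prenyl alkene, methyl transfer from aluminium and intermolecular transfer of the isopropylidene unit; the much higher nucleophilicity of the aluminium enolate, its position ortho to O1 within the ion pair, the low temperature and the silyl caps on both phenols should secure this, and O-recombination only returns 15.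

Step 9
Reactants: 17 chroman-4-one
Product: 19 2,2-dimethyl-8-(3-methylbut-2-en-1-yl)-7-(triisopropylsilyloxy)-5-{2-[4-(triisopropylsilyloxy)phenyl]ethyl}-2H-chromene, via chroman-4-ol 18 (not isolated)
Conditions: NaBH4, THF/MeOH, 0 °C to rt; aqueous work-up; then p-TsOH·H2O (5 mol %), toluene, 60 °C
Reagents that add atoms: none
Why: NaBH4 should reduce the aryl ketone to the racemic benzylic alcohol, which ionises under mild acid to a cation stabilised by O1 (ortho) and the C7 silyloxy group (para) and loses a C3 proton to give the conjugated 2H-chromene (hydride reduction followed by E1 dehydration), erasing the carbinol stereocenter.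

Step 10
Reactants: 19 bis-silylated chromene
Product: 20 5-[2-(4-hydroxyphenyl)ethyl]-2,2-dimethyl-8-(3-methylbut-2-en-1-yl)-2H-chromen-7-ol
Conditions: Bu4NF (2.5 equiv), THF, 0 °C; AcOH
Reagents that add atoms: none
Why: Fluoride-induced cleavage of both aryl silyl ethers (Si–F bond formation) should free the two phenols under conditions that leave the chromene and prenyl alkenes untouched.

Step 11
Reactants: 20 chromene diphenol
Product: 21 7-hydroxy-5-[2-(4-hydroxyphenyl)ethyl]-2,2-dimethyl-8-(3-methylbut-2-en-1-yl)-2H-chromene-6-carboxylic acid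
Conditions: MeOMgOCO2Me (2 M in DMF, excess), 120 °C; cold 1 M HCl
Reagents that add atoms: methyl magnesium carbonate MeOMgOCO2Me, COC(=O)O[Mg]OC
Why: Kolbe–Schmitt-type carboxylation with methyl magnesium carbonate: the magnesium phenoxide of electron-rich ring A should deliver CO2 to its only free position C6 (ortho to 7-OH, para to O1) and hold the product as a magnesium salicylate chelate, while the simple para-alkylphenol of ring B is not activated enough to react; this reaction type is established for alkylresorcinols and their chromene monoethers.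

Step 12
Reactants: 21 chromene carboxylic acid
Product: 22 methyl 7-hydroxy-5-[2-(4-hydroxyphenyl)ethyl]-2,2-dimethyl-8-(3-methylbut-2-en-1-yl)-2H-chromene-6-carboxylate (target)
Conditions: Me3SiCHN2 (1.1 equiv), toluene/MeOH 4:1, 0 °C
Reagents that add atoms: trimethylsilyldiazomethane, C[Si](C)(C)C=[N+]=[N-]
Why: Esterification with trimethylsilyldiazomethane in methanol: only the carboxylic acid is acidic enough to protonate the diazo compound, so both phenols should stay free.

**Compound list**
1 | 3-(4-hydroxyphenyl)propanoic acid | OC(=O)CCc1ccc(O)cc1 | starting material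
2 | triisopropylsilyl 3-[4-(triisopropylsilyloxy)phenyl]propanoate | CC(C)[Si](C(C)C)(C(C)C)OC(=O)CCc1ccc(O[Si](C(C)C)(C(C)C)C(C)C)cc1 | intermediate (not isolated)
3 | 3-[4-(triisopropylsilyloxy)phenyl]propanoic acid | OC(=O)CCc1ccc(O[Si](C(C)C)(C(C)C)C(C)C)cc1 | intermediate
4 | 2,2-dimethyl-1,3-dioxane-4,6-dione (Meldrum's acid) | CC1(C)OC(=O)CC(=O)O1 | starting material
5 | 3-methylbut-2-en-1-ol (prenol) | CC(C)=CCO | starting material
6 | 3-[(3-methylbut-2-en-1-yl)oxy]-3-oxopropanoic acid | CC(C)=CCOC(=O)CC(=O)O | intermediate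
7 | 2,2,6-trimethyl-4H-1,3-dioxin-4-one | CC1=CC(=O)OC(C)(C)O1 | starting material
8 | 3-methylbut-2-en-1-yl 3-(1H-imidazol-1-yl)-3-oxopropanoate | CC(C)=CCOC(=O)CC(=O)n1ccnc1 | intermediate (not isolated)
9 | 3-methylbut-2-en-1-yl 4-(2,2-dimethyl-4-oxo-4H-1,3-dioxin-6-yl)-3-oxobutanoate | CC(C)=CCOC(=O)CC(=O)CC1=CC(=O)OC(C)(C)O1 | intermediate
10 | 3-[4-(triisopropylsilyloxy)phenyl]propanoyl chloride | ClC(=O)CCc1ccc(O[Si](C(C)C)(C(C)C)C(C)C)cc1 | intermediate (not isolated)
11 | 3-methylbut-2-en-1-yl 2-[(2,2-dimethyl-4-oxo-4H-1,3-dioxin-6-yl)acetyl]-3-oxo-5-[4-(triisopropylsilyloxy)phenyl]pentanoate (racemic, enolisable) | CC(C)=CCOC(=O)C(C(=O)CC1=CC(=O)OC(C)(C)O1)C(=O)CCc1ccc(O[Si](C(C)C)(C(C)C)C(C)C)cc1 | intermediate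
12 | 6-{2,4-dioxo-1-(3-methylbut-2-en-1-yl)-6-[4-(triisopropylsilyloxy)phenyl]hexyl}-2,2-dimethyl-4H-1,3-dioxin-4-one (racemic, enolisable) | CC(C)=CCC(C(=O)CC(=O)CCc1ccc(O[Si](C(C)C)(C(C)C)C(C)C)cc1)C1=CC(=O)OC(C)(C)O1 | intermediate (not isolated)
13 | 7-hydroxy-2,2-dimethyl-8-(3-methylbut-2-en-1-yl)-5-{2-[4-(triisopropylsilyloxy)phenyl]ethyl}-4H-1,3-benzodioxin-4-one | CC(C)=CCc1c(O)cc(CCc2ccc(O[Si](C(C)C)(C(C)C)C(C)C)cc2)c2c1OC(C)(C)OC2=O | intermediate
14 | 2,2-dimethyl-8-(3-methylbut-2-en-1-yl)-7-(triisopropylsilyloxy)-5-{2-[4-(triisopropylsilyloxy)phenyl]ethyl}-4H-1,3-benzodioxin-4-one | CC(C)=CCc1c(O[Si](C(C)C)(C(C)C)C(C)C)cc(CCc2ccc(O[Si](C(C)C)(C(C)C)C(C)C)cc2)c2c1OC(C)(C)OC2=O | intermediate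
15 | 2,2-dimethyl-4-methylidene-8-(3-methylbut-2-en-1-yl)-7-(triisopropylsilyloxy)-5-{2-[4-(triisopropylsilyloxy)phenyl]ethyl}-4H-1,3-benzodioxine | CC(C)=CCc1c(O[Si](C(C)C)(C(C)C)C(C)C)cc(CCc2ccc(O[Si](C(C)C)(C(C)C)C(C)C)cc2)c2c1OC(C)(C)OC2=C | intermediate
16 | ion pair: chlorodimethylaluminate enolate of the aryl methyl ketone bearing the ortho aryloxy-isopropylidene oxocarbenium ion | C=C(O[Al-](C)(C)Cl)c1c(CCc2ccc(O[Si](C(C)C)(C(C)C)C(C)C)cc2)cc(O[Si](C(C)C)(C(C)C)C(C)C)c(CC=C(C)C)c1[O+]=C(C)C | intermediate (not isolated)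
17 | 2,2-dimethyl-8-(3-methylbut-2-en-1-yl)-7-(triisopropylsilyloxy)-5-{2-[4-(triisopropylsilyloxy)phenyl]ethyl}-2,3-dihydro-4H-chromen-4-one | CC(C)=CCc1c(O[Si](C(C)C)(C(C)C)C(C)C)cc(CCc2ccc(O[Si](C(C)C)(C(C)C)C(C)C)cc2)c2c1OC(C)(C)CC2=O | intermediate
18 | racemic 2,2-dimethyl-8-(3-methylbut-2-en-1-yl)-7-(triisopropylsilyloxy)-5-{2-[4-(triisopropylsilyloxy)phenyl]ethyl}-3,4-dihydro-2H-chromen-4-ol | CC(C)=CCc1c(O[Si](C(C)C)(C(C)C)C(C)C)cc(CCc2ccc(O[Si](C(C)C)(C(C)C)C(C)C)cc2)c2c1OC(C)(C)CC2O | intermediate (not isolated)
19 | 2,2-dimethyl-8-(3-methylbut-2-en-1-yl)-7-(triisopropylsilyloxy)-5-{2-[4-(triisopropylsilyloxy)phenyl]ethyl}-2H-chromene | CC(C)=CCc1c(O[Si](C(C)C)(C(C)C)C(C)C)cc(CCc2ccc(O[Si](C(C)C)(C(C)C)C(C)C)cc2)c2c1OC(C)(C)C=C2 | intermediate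
20 | 5-[2-(4-hydroxyphenyl)ethyl]-2,2-dimethyl-8-(3-methylbut-2-en-1-yl)-2H-chromen-7-ol | CC(C)=CCc1c(O)cc(CCc2ccc(O)cc2)c2c1OC(C)(C)C=C2 | intermediate
21 | 7-hydroxy-5-[2-(4-hydroxyphenyl)ethyl]-2,2-dimethyl-8-(3-methylbut-2-en-1-yl)-2H-chromene-6-carboxylic acid | CC(C)=CCc1c(O)c(C(=O)O)c(CCc2ccc(O)cc2)c2c1OC(C)(C)C=C2 | intermediate
22 | methyl 7-hydroxy-5-[2-(4-hydroxyphenyl)ethyl]-2,2-dimethyl-8-(3-methylbut-2-en-1-yl)-2H-chromene-6-carboxylate (achiral) | COC(=O)c1c(O)c(CC=C(C)C)c2c(c1CCc1ccc(O)cc1)C=CC(C)(C)O2 | target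

**Step count and risks**
Total steps: 12. Longest linear sequence: 11 steps (steps 2 to 12, from Meldrum's acid and prenol); step 1 is a one-step branch that joins at step 4.

Steps most likely to fail:

1. Step 8 (proposed new method). The ketal may ionise without productive ring closure: capture of the oxocarbenium ion by the neighbouring prenyl alkene, methyl transfer from aluminium, or loss of the isopropylidene unit on work-up. The fallback uses known chemistry, sets out from 14 and so also bypasses step 7. Addition of MeLi (THF, −78 °C) to the dioxinone carbonyl should open the acetonide with loss of acetone and give the ortho-hydroxyacetophenone 1-[2-hydroxy-3-(3-methylbut-2-en-1-yl)-4-(triisopropylsilyloxy)-6-{2-[4-(triisopropylsilyloxy)phenyl]ethyl}phenyl]ethan-1-one F1; the phenoxide formed on collapse should protect the ketone from a second addition. Kabbe condensation of F1 with acetone and pyrrolidine (EtOH, reflux; enamine aldol condensation then oxa-Michael closure) should give chromanone 17, where the route is rejoined.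

2. Step 11. Carboxylation at the crowded position between the 7-OH and the arylethyl chain may be slow, with thermal decarboxylation of the product and thermal opening of the chromene at 120 °C. The fallback sets out from 20. Vilsmeier–Haack formylation (POCl3, DMF, 0 °C to rt; aqueous NaOAc) should attack the most electron-rich arene position C6 and give 7-hydroxy-5-[2-(4-hydroxyphenyl)ethyl]-2,2-dimethyl-8-(3-methylbut-2-en-1-yl)-2H-chromene-6-carbaldehyde F2. Pinnick oxidation (NaClO2, NaH2PO4, excess 2-methylbut-2-ene, t-BuOH/H2O) should then give acid 21, where the route is rejoined.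

3. Step 9. Under the acidic dehydration the C7 silyl group may be lost, followed by cyclisation of the prenyl group onto the freed phenol, or the electron-rich chromene may dimerise cationically. The fallback sets out from 17 and avoids acid. Enolisation and triflation (KN(SiMe3)2, PhNTf2, THF, −78 °C) should give the enol triflate 2,2-dimethyl-8-(3-methylbut-2-en-1-yl)-7-(triisopropylsilyloxy)-5-{2-[4-(triisopropylsilyloxy)phenyl]ethyl}-2H-chromen-4-yl trifluoromethanesulfonate F3. Palladium-catalysed formate reduction (Pd(OAc)2, PPh3, Bu3N, HCO2H, DMF, 60 °C) should then give chromene 19, where the route is rejoined.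

Further compounds
F1 | step 8 | 1-[2-hydroxy-3-(3-methylbut-2-en-1-yl)-4-(triisopropylsilyloxy)-6-{2-[4-(triisopropylsilyloxy)phenyl]ethyl}phenyl]ethan-1-one | CC(=O)c1c(O)c(CC=C(C)C)c(O[Si](C(C)C)(C(C)C)C(C)C)cc1CCc1ccc(O[Si](C(C)C)(C(C)C)C(C)C)cc1
F2 | step 11 | 7-hydroxy-5-[2-(4-hydroxyphenyl)ethyl]-2,2-dimethyl-8-(3-methylbut-2-en-1-yl)-2H-chromene-6-carbaldehyde | CC(C)=CCc1c(O)c(C=O)c(CCc2ccc(O)cc2)c2c1OC(C)(C)C=C2
F3 | step 9 | 2,2-dimethyl-8-(3-methylbut-2-en-1-yl)-7-(triisopropylsilyloxy)-5-{2-[4-(triisopropylsilyloxy)phenyl]ethyl}-2H-chromen-4-yl trifluoromethanesulfonate | CC(C)=CCc1c(O[Si](C(C)C)(C(C)C)C(C)C)cc(CCc2ccc(O[Si](C(C)C)(C(C)C)C(C)C)cc2)c2c1OC(C)(C)C=C2OS(=O)(=O)C(F)(F)F
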